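**Retrosynthetic overview**
1. The target is a normal labdane: 5α-H, 10β-CH3 (C20), 9β side chain, C7=C8, 4α-CH3 (C18), axial 4β-CH2O-angelate (C19) and a 13Z acid. The late cuts are C19–O (angeloylation), C13–C16 (syn addition of Me2CuLi to a C13≡C14 ynoate, which gives 13Z), C14–C15 and C12–C13 (acetylide chemistry), and C9–C11 (Johnson–Claisen from a 7β-ol, which also places the olefin at C7=C8).
2. The 8(9)-en-7β-ol comes from a 7-en-9β-ol by hydroxyl-directed β-epoxidation and a radical Wharton-type 1,3-transposition. Oxygen at C9, oxygen at C7 and carbon at C9 follow one another on the β face. Alkaline peroxide on the 9-ketone would attack the α face and lead to the 9-epimer.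
3. Ring A is closed second. C2–C3 forms by iodine–lithium exchange and 6-endo conjugate addition to a C4 acrylate, and C4–C18 forms by methylation of the resulting enolate in the same flask.
4. The plan rests on this feature: ring B (C5–C10), with C17 on C8 of the C7=C8 olefin and C4 attached to C5, is the ten-carbon skeleton of (R)-carvone. The carvone stereocentre is C5, its carbonyl carbon is C9, and its α′ carbon is C10, which takes C20 and then C1–C2 anti to C4. Its isopropenyl group supplies C3, C4 and C19.
5. C9 passes the key step as a 9β-silyl ether. A ketone between quaternary C10 and methyl-bearing C8 resists ketalisation, and ketalisation acid would strip the tert-butyl ester. Ring order: B (chiral pool), then A.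

Key step: step 12

Remark: labdane numbering is used for every compound, β is the face of the C20 methyl and α the face of H-5. The carbinol of step 10 is taken to be the 9β epimer for the reason given there, and any 9α epimer is removed by chromatography at that stage.

Step 1
Reactants: 1 (R)-(−)-carvone; 2 iodomethane
Product: 4 6-methylcarvone (CH3 on C10; both C10 epimers), via carvone lithium dienolate 3 (not isolated)
Conditions: LiN(i-Pr)2, THF, −78 °C; MeI, −78 → 0 °C
Reagents that add atoms: iodomethane, CI
Why: Kinetic α′-deprotonation of the cross-conjugated enone and SN2 methylation of the dienolate install C20; the C10 configuration formed here is erased in step 2 and needs no control.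

Step 2
Reactants: 4 6-methylcarvone; 5 allyl bromide
Product: 7 10α-allyl-10β-methyl enone (allyl trans and methyl cis to the C5 isopropenyl group), via lithium dienolate 6 (not isolated)
Conditions: LiN(i-Pr)2, THF, −78 → −20 °C; allyl bromide, DMPU, −78 °C → rt
Reagents that add atoms: allyl bromide, C=CCBr
Why: In this second α′-enolate alkylation the tetrasubstituted enolate is attacked on the face anti to the neighbouring C5 isopropenyl group, so C10 is set by substrate control with C1 trans to C4, which fixes the later trans ring fusion.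

Step 3
Reactants: 7 10α-allyl-10β-methyl enone
Product: 8 allylic chloride (C5 substituent now C3H2=C4–C19H2Cl)
Conditions: Ca(OCl)2, CO2 (s), CH2Cl2–H2O, 0 °C
Reagents that add atoms: calcium hypochlorite, [Ca+2].[O-]Cl.[O-]Cl
Why: Ene-type allylic chlorination by HOCl selects the electron-rich 1,1-disubstituted alkene over the monosubstituted allyl group and the deactivated enone, and it shifts the double bond so that the old methyl becomes the C3 methylene and the old methylene becomes C19.

Step 4
Reactants: 8 allylic chloride
Product: 9 enal (2-substituted acrolein: C3H2=C4–C19HO)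
Conditions: NMO, NaI (cat.), NaHCO3, MeCN, 50 °C
Reagents that add atoms: N-methylmorpholine N-oxide, C[N+]1([O-])CCOCC1
Why: In this Kornblum-type amine-oxide oxidation the N-oxide oxygen displaces the allylic halide by SN2 and base-induced loss of N-methylmorpholine releases the aldehyde, leaving the enone and the allyl group untouched.

Step 5
Reactants: 9 enal
Product: 10 2-substituted acrylic acid (C19O2H)
Conditions: NaClO2, NaH2PO4, 2-methyl-2-butene, t-BuOH–H2O, 0 °C → rt
Reagents that add atoms: sodium chlorite, [Na+].[O-]Cl=O
Why: Pinnick oxidation converts the enal into the acid, and the large excess of 2-methyl-2-butene traps HOCl before it can reach the allyl group.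

Step 6
Reactants: 10 acrylic acid
Product: 11 tert-butyl acrylate
Conditions: Cl3CC(=NH)Ot-Bu, BF3·OEt2 (cat.), CH2Cl2–cyclohexane, rt
Reagents that add atoms: tert-butyl 2,2,2-trichloroacetimidate, CC(C)(C)OC(=N)C(Cl)(Cl)Cl
Why: Acid-catalysed tert-butyl transfer from the trichloroacetimidate esterifies the acid under conditions too mild to move any of the three alkenes.

Step 7
Reactants: 11 tert-butyl acrylate
Product: 13 keto aldehyde (C10–C1H2–C2HO), via vicinal diol 12 (not isolated)
Conditions: OsO4 (cat.), NaIO4, 2,6-lutidine, dioxane–H2O, rt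
Reagents that add atoms: osmium tetroxide, O=[Os](=O)(=O)=O; sodium periodate, [Na+].[O-]I(=O)(=O)=O
Why: In this Lemieux–Johnson cleavage OsO4 dihydroxylates the terminal allyl alkene, the only alkene not conjugated to a carbonyl group and the least hindered one, and periodate cuts the diol to leave the two-carbon arm C1–C2.

Step 8
Reactants: 13 keto aldehyde
Product: 14 keto alcohol (C2H2OH)
Conditions: NaBH4, THF–MeOH, −78 → −40 °C
Reagents that add atoms: none
Why: Chemoselective borohydride reduction works because the unhindered aldehyde reacts far faster than the conjugated C9 ketone flanked by quaternary C10, and the acrylate ester is inert.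

Step 9
Reactants: 14 keto alcohol
Product: 15 keto iodide (C2H2I)
Conditions: I2, PPh3, imidazole, CH2Cl2, 0 °C
Reagents that add atoms: iodine, II
Why: Appel-type iodination proceeds by SN2 at the unhindered primary carbon, and doing it while C9 is still a ketone leaves no hydroxyl group that could close a tetrahydrofuran onto C2.

Step 10
Reactants: 15 keto iodide
Product: 16 9β-allylic alcohol (iodide and acrylate intact)
Conditions: NaBH4, CeCl3·7H2O, MeOH, −20 → 0 °C
Reagents that add atoms: none
Why: Luche 1,2-reduction should deliver hydride from the α face, away from the C20 methyl and the C5 substituent that both sit on the β face (the sense in which carvone gives cis-carveol), so the temporary C9 centre should be 9β-OH, and the product is silylated without storage.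

Step 11
Reactants: 16 9β-allylic alcohol
Product: 17 key-step precursor (9β-OTBS; 10α-CH2CH2I; 10β-CH3; tert-butyl acrylate on C5)
Conditions: TBSOTf, 2,6-lutidine, CH2Cl2, −78 → 0 °C
Reagents that add atoms: tert-butyldimethylsilyl triflate, CC(C)(C)[Si](C)(C)OS(=O)(=O)C(F)(F)F
Why: The silyl triflate silylates the hindered carbinol under non-nucleophilic buffered conditions at low temperature, where O-silylation is faster than attack on the tert-butyl ester.

Step 12
Reactants: 17 key-step precursor; 2 iodomethane
Product: 20 trans-decalin tert-butyl ester (5α-H; 10β-CH3; 4α-CH3; axial 4β-CO2t-Bu; C7=C8; 9β-OTBS), via C2 organolithium 18 (not isolated), via C4 lithium ester enolate 19 (not isolated)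
Conditions: t-BuLi (2.1 equiv), THF–Et2O–pentane, −100 → −78 °C; MeI, DMPU, −78 → 0 °C
Reagents that add atoms: iodomethane, CI
Why: Iodine–lithium exchange at the primary C2–I bond at −100 °C is faster than any addition of t-BuLi to the ester or the alkene (the second equivalent destroys t-BuI), the C2 carbanion 18 adds to the unsubstituted C3 methylene of the C4 acrylate, and the exocyclic ester enolate 19 is then alkylated at C4 by MeI. The closest known reaction type is the halogen–metal-exchange-initiated intramolecular conjugate addition of ω-iodoalkyl α,β-unsaturated tert-butyl esters with alkylative trapping of the enolate. Ring A closes in the 6-endo-trig mode (C2–C3) because the tether sits on the α carbon C4, and the alternative 5-exo attack at C4 is anti-Michael and would leave an unstabilised primary carbanion. The ring fusion is not created here: C1 and C4 are already trans on ring B, so only the diequatorial conformer can close and a trans-decalin results. The one new stereocentre, C4, is controlled by the axial C20 methyl, which shields the β face of 19 in a 1,3-diaxial sense, so MeI enters equatorially from the α face and C18 ends α with C19 axial β, as is known for C4 ester enolates of 10-methyl-trans-decalins. The selectivity needed is exchange before addition and 1,4- before 1,2-attack (acyl attack at C19 would also make a six-membered ring), and it is secured by the very fast exchange of a primary iodide, the bulk of the tert-butoxy group, the open CH2 terminus and the absence of a free carbonyl at C9.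

Step 13
Reactants: 20 trans-decalin tert-butyl ester
Product: 21 7-en-9β-ol
Conditions: Bu4NF, THF, 60 °C
Reagents that add atoms: none
Why: Fluoride desilylation works because fluoride attacks the exposed silicon and not the crowded carbinol carbon, and nothing else in the molecule is sensitive to base.

Step 14
Reactants: 21 7-en-9β-ol
Product: 22 7β,8β-epoxy-9β-ol
Conditions: VO(acac)2 (cat.), t-BuOOH, toluene, rt → 50 °C
Reagents that add atoms: tert-butyl hydroperoxide, CC(C)(C)OO
Why: In this hydroxyl-directed vanadium-catalysed epoxidation the peroxide is delivered within the vanadate ester of the 9β-alcohol, so oxygen can only reach the β face of C7=C8 (C7 and C8 are set by C9, the same override of an angular methyl that steroidal 4-en-3β-ols show), and the undirected α-face reaction is negligible with this catalyst.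

Step 15
Reactants: 22 7β,8β-epoxy-9β-ol; 2 iodomethane
Product: 24 C9 S-methyl xanthate, via sodium xanthate 23 (not isolated)
Conditions: NaH, imidazole (cat.), THF, 0 °C; CS2; MeI, rt
Reagents that add atoms: carbon disulfide, S=C=S; iodomethane, CI
Why: Xanthate formation is chosen because CS2 is small enough for the neopentyl C9 alkoxide, the cis relation of alkoxide and epoxide rules out Payne migration, and no β-hydrogen is available for Chugaev elimination.

Step 16
Reactants: 24 C9 S-methyl xanthate
Product: 25 8(9)-en-7β-ol
Conditions: Bu3SnH, AIBN, toluene, 100 °C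
Reagents that add atoms: none
Why: Barton–McCombie-type C9–O homolysis gives an oxiranylcarbinyl radical that opens at C8–O faster than it is reduced (the radical counterpart of the Wharton transposition), the C7 alkoxy radical takes hydrogen from Bu3SnH, and the C7–O bond is never broken, so the 7β configuration is kept.

Step 17
Reactants: 25 8(9)-en-7β-ol; 26 triethyl orthoacetate
Product: 28 C12 ethyl ester C19 tert-butyl ester (9β-CH2CO2Et; 9α-H; C7=C8), via C7 ketene acetal 27 (not isolated)
Conditions: MeC(OEt)3, EtCO2H (cat.), 140 °C, EtOH distilled off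
Reagents that add atoms: triethyl orthoacetate, CC(OCC)(OCC)OCC
Why: In the Johnson–Claisen rearrangement the [3,3] shift of ketene acetal 27 is suprafacial, so C9–C11 forms on the β face from which C7–O departs (C9 is set by chirality transfer from C7, as in the angular alkylation of steroidal 4-en-3β-ols next to C10) and the olefin lands at C7=C8.

Step 18
Reactants: 28 diester
Product: 29 12,19-diol
Conditions: LiAlH4 (excess), THF, reflux
Reagents that add atoms: none
Why: Hydride reduces both esters in one operation; the axial neopentyl tert-butyl ester needs excess reagent at reflux, and the trisubstituted alkene is inert under those conditions.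

Step 19
Reactants: 29 12,19-diol
Product: 30 12-iodo-19-ol
Conditions: I2, PPh3, imidazole (1 equiv each), CH2Cl2, 0 °C
Reagents that add atoms: iodine, II
Why: Appel-type iodination is site-selective because only the unhindered C12 alkoxyphosphonium ion can be displaced by iodide, whereas the axial neopentyl C19 hydroxyl cannot undergo SN2 and is returned on work-up.

Step 20
Reactants: 30 12-iodo-19-ol
Product: 31 19-OTBS 12-iodide
Conditions: TBSOTf, 2,6-lutidine, CH2Cl2, 0 °C
Reagents that add atoms: tert-butyldimethylsilyl triflate, CC(C)(C)[Si](C)(C)OS(=O)(=O)C(F)(F)F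
Why: The reactive silyl triflate silylates the hindered primary alcohol quickly and without a nucleophilic base that could alkylate on the iodide.

Step 21
Reactants: 31 19-OTBS 12-iodide; 32 lithium acetylide ethylenediamine complex
Product: 33 terminal alkyne (C13≡C14H)
Conditions: LiC≡CH·H2NCH2CH2NH2, DMSO, rt
Reagents that add atoms: lithium acetylide ethylenediamine complex, [Li]C#C.NCCN
Why: SN2 alkylation of acetylide by an unhindered primary iodide in a dipolar aprotic solvent forms C12–C13 and is tolerated by a primary TBS ether.

Step 22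
Reactants: 33 terminal alkyne; 34 di-tert-butyl dicarbonate
Product: 36 tert-butyl ynoate (C13≡C14–C15O2t-Bu), via lithium acetylide 35 (not isolated)
Conditions: n-BuLi, THF, −78 °C; Boc2O, −78 → 0 °C
Reagents that add atoms: di-tert-butyl dicarbonate, CC(C)(C)OC(=O)OC(=O)OC(C)(C)C
Why: C-acylation of the lithium acetylide by Boc2O installs C15 directly as an ester that is inert to cuprates and can later be removed without base.

Step 23
Reactants: 36 tert-butyl ynoate; 37 methyllithium
Product: 40 13Z tert-butyl enoate (C16 installed), via lithium dimethylcuprate 38 (not isolated), via alkenylcuprate 39 (not isolated)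
Conditions: MeLi, CuI, THF, 0 °C; 36, −78 °C; aq NH4Cl, −78 °C
Reagents that add atoms: methyllithium (delivered as Me2CuLi), [Li]C
Why: Carbocupration of the ynoate is a syn addition, so C16 and copper end up cis and C12 and C15 end up cis (13Z), and protonation at −78 °C precedes any equilibration through the allenolate.

Step 24
Reactants: 40 13Z tert-butyl enoate
Product: 41 19-alcohol
Conditions: Bu4NF, THF, rt
Reagents that add atoms: none
Why: Fluoride desilylation of the primary silyl ether leaves the tert-butyl enoate and both olefin geometries untouched.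

Step 25
Reactants: 41 19-alcohol; 42 angelic acid
Product: 44 19-angelate tert-butyl ester, via angelic 2,4,6-trichlorobenzoic anhydride 43 (not isolated)
Conditions: 2,4,6-trichlorobenzoyl chloride, Et3N, toluene, rt; then 41, 80 °C
Reagents that add atoms: angelic acid, C/C=C(/C)C(=O)O
Why: Yamaguchi-type mixed-anhydride esterification is run without a nucleophilic pyridine catalyst, the variant known to acylate hindered alcohols with angelic acid without Z to E isomerisation to the tiglate.

Step 26
Reactants: 44 19-angelate tert-butyl ester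
Product: 46 target acid CNP0249147.1, via trimethylsilyl ester 45 (not isolated)
Conditions: TMSOTf, 2,6-lutidine, CH2Cl2, 0 °C; aq citric acid
Reagents that add atoms: none
Why: Silyl-triflate-mediated cleavage converts the tert-butyl ester into the silyl ester with loss of isobutene in a buffered medium, which avoids both protonation of C7=C8 and saponification or isomerisation of the angelate, and mild aqueous work-up frees the acid.

**Compound list**
1 | (R)-(−)-carvone | CC1=CC[C@H](CC1=O)C(C)=C | starting material
2 | iodomethane | CI | starting material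
3 | carvone lithium dienolate (OLi on C9, C9=C10, C7=C8) | CC1=CC[C@H](C=C1O[Li])C(C)=C | intermediate
4 | 6-methylcarvone (CH3 on C10, both C10 epimers, 5α-H) | CC1C(=O)C(C)=CC[C@H]1C(C)=C | intermediate
5 | allyl bromide | C=CCBr | starting material
6 | lithium dienolate of 4 (tetrasubstituted C9=C10) | CC1=C(O[Li])C(C)=CC[C@H]1C(C)=C | intermediate
7 | 10α-allyl-10β-methyl enone (C9 ketone, C7=C8 with C17 on C8, 5α-H, isopropenyl on C5 trans to allyl) | C=CC[C@]1(C)C(=O)C(C)=CC[C@H]1C(C)=C | intermediate
8 | allylic chloride (as 7, C5 substituent 3-chloroprop-1-en-2-yl) | C=CC[C@]1(C)C(=O)C(C)=CC[C@H]1C(=C)CCl | intermediate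
9 | enal (as 7, C5 substituent 1-formylvinyl) | C=CC[C@]1(C)C(=O)C(C)=CC[C@H]1C(=C)C=O | intermediate
10 | acrylic acid (as 7, C5 substituent 1-carboxyvinyl) | C=CC[C@]1(C)C(=O)C(C)=CC[C@H]1C(=C)C(=O)O | intermediate
11 | tert-butyl acrylate (as 10, tert-butyl ester) | C=CC[C@]1(C)C(=O)C(C)=CC[C@H]1C(=C)C(=O)OC(C)(C)C | intermediate
12 | vicinal diol from the allyl group of 11 (carbinol centre undefined) | OCC(O)C[C@]1(C)C(=O)C(C)=CC[C@H]1C(=C)C(=O)OC(C)(C)C | intermediate
13 | keto aldehyde (10α-CH2CHO) | O=CC[C@]1(C)C(=O)C(C)=CC[C@H]1C(=C)C(=O)OC(C)(C)C | intermediate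
14 | keto alcohol (10α-CH2CH2OH) | OCC[C@]1(C)C(=O)C(C)=CC[C@H]1C(=C)C(=O)OC(C)(C)C | intermediate
15 | keto iodide (10α-CH2CH2I) | ICC[C@]1(C)C(=O)C(C)=CC[C@H]1C(=C)C(=O)OC(C)(C)C | intermediate
16 | 9β-allylic alcohol (10α-CH2CH2I, 10β-CH3, 5α-H, tert-butyl acrylate on C5) | ICC[C@]1(C)[C@@H](O)C(C)=CC[C@H]1C(=C)C(=O)OC(C)(C)C | intermediate
17 | key-step precursor (as 16, 9β-OTBS) | ICC[C@]1(C)[C@@H](O[Si](C)(C)C(C)(C)C)C(C)=CC[C@H]1C(=C)C(=O)OC(C)(C)C | intermediate
18 | C2 organolithium from 17 | [Li]CC[C@]1(C)[C@@H](O[Si](C)(C)C(C)(C)C)C(C)=CC[C@H]1C(=C)C(=O)OC(C)(C)C | intermediate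
19 | C4 lithium ester enolate (trans-decalin, exocyclic C4=C19) | CC(C)(C)OC(O[Li])=C1CCC[C@]2(C)[C@@H](O[Si](C)(C)C(C)(C)C)C(C)=CC[C@@H]12 | intermediate
20 | trans-decalin tert-butyl ester (5α-H, 10β-CH3, 4α-CH3, axial 4β-CO2t-Bu, C7=C8, 9β-OTBS) | CC(C)(C)OC(=O)[C@@]1(C)CCC[C@]2(C)[C@@H](O[Si](C)(C)C(C)(C)C)C(C)=CC[C@@H]12 | intermediate
21 | 7-en-9β-ol (as 20, free 9β-OH) | CC(C)(C)OC(=O)[C@@]1(C)CCC[C@]2(C)[C@@H](O)C(C)=CC[C@@H]12 | intermediate
22 | 7β,8β-epoxy-9β-ol | CC(C)(C)OC(=O)[C@@]1(C)CCC[C@]2(C)[C@@H](O)[C@@]3(C)O[C@H]3C[C@@H]12 | intermediate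
23 | sodium xanthate of 22 | CC(C)(C)OC(=O)[C@@]1(C)CCC[C@]2(C)[C@@H](OC(=S)[S-])[C@@]3(C)O[C@H]3C[C@@H]12.[Na+] | intermediate
24 | C9 S-methyl xanthate of 22 | CC(C)(C)OC(=O)[C@@]1(C)CCC[C@]2(C)[C@@H](OC(=S)SC)[C@@]3(C)O[C@H]3C[C@@H]12 | intermediate
25 | 8(9)-en-7β-ol (C9H=C8(CH3), 7β-OH) | CC(C)(C)OC(=O)[C@@]1(C)CCC[C@]2(C)C=C(C)[C@@H](O)C[C@@H]12 | intermediate
26 | triethyl orthoacetate | CC(OCC)(OCC)OCC | starting material
27 | C7 ketene acetal (7β-OC(OEt)=CH2) | CC(C)(C)OC(=O)[C@@]1(C)CCC[C@]2(C)C=C(C)[C@@H](OC(=C)OCC)C[C@@H]12 | intermediate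
28 | diester (9β-CH2CO2Et, 9α-H, C7=C8, axial C19 tert-butyl ester) | CC(C)(C)OC(=O)[C@@]1(C)CCC[C@]2(C)[C@@H](CC(=O)OCC)C(C)=CC[C@@H]12 | intermediate
29 | 12,19-diol | OC[C@@]1(C)CCC[C@]2(C)[C@@H](CCO)C(C)=CC[C@@H]12 | intermediate
30 | 12-iodo-19-ol | OC[C@@]1(C)CCC[C@]2(C)[C@@H](CCI)C(C)=CC[C@@H]12 | intermediate
31 | 19-OTBS 12-iodide | CC(C)(C)[Si](C)(C)OC[C@@]1(C)CCC[C@]2(C)[C@@H](CCI)C(C)=CC[C@@H]12 | intermediate
32 | lithium acetylide ethylenediamine complex | [Li]C#C.NCCN | starting material
33 | terminal alkyne (C11–C12–C13≡C14H, 19-OTBS) | CC(C)(C)[Si](C)(C)OC[C@@]1(C)CCC[C@]2(C)[C@@H](CCC#C)C(C)=CC[C@@H]12 | intermediate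
34 | di-tert-butyl dicarbonate | CC(C)(C)OC(=O)OC(=O)OC(C)(C)C | starting material
35 | lithium acetylide of 33 | CC(C)(C)[Si](C)(C)OC[C@@]1(C)CCC[C@]2(C)[C@@H](CCC#C[Li])C(C)=CC[C@@H]12 | intermediate
36 | tert-butyl ynoate | CC(C)(C)[Si](C)(C)OC[C@@]1(C)CCC[C@]2(C)[C@@H](CCC#CC(=O)OC(C)(C)C)C(C)=CC[C@@H]12 | intermediate
37 | methyllithium | [Li]C | starting material
38 | lithium dimethylcuprate | [Li+].C[Cu-]C | intermediate
39 | alkenylcuprate (Cu on C14 cis to C16) | CC(C)(C)[Si](C)(C)OC[C@@]1(C)CCC[C@]2(C)[C@@H](CC/C(C)=C(/[Cu-]C)C(=O)OC(C)(C)C)C(C)=CC[C@@H]12.[Li+] | intermediate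
40 | 13Z tert-butyl enoate, 19-OTBS | CC(C)(C)[Si](C)(C)OC[C@@]1(C)CCC[C@]2(C)[C@@H](CC/C(C)=C\C(=O)OC(C)(C)C)C(C)=CC[C@@H]12 | intermediate
41 | 19-alcohol, 13Z tert-butyl enoate | OC[C@@]1(C)CCC[C@]2(C)[C@@H](CC/C(C)=C\C(=O)OC(C)(C)C)C(C)=CC[C@@H]12 | intermediate
42 | angelic acid ((Z)-2-methylbut-2-enoic acid) | C/C=C(/C)C(=O)O | starting material
43 | angelic 2,4,6-trichlorobenzoic anhydride | C/C=C(/C)C(=O)OC(=O)c1c(Cl)cc(Cl)cc1Cl | intermediate
44 | 19-angelate, 13Z tert-butyl enoate | C/C=C(/C)C(=O)OC[C@@]1(C)CCC[C@]2(C)[C@@H](CC/C(C)=C\C(=O)OC(C)(C)C)C(C)=CC[C@@H]12 | intermediate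
45 | 19-angelate, C15 trimethylsilyl ester | C/C=C(/C)C(=O)OC[C@@]1(C)CCC[C@]2(C)[C@@H](CC/C(C)=C\C(=O)O[Si](C)(C)C)C(C)=CC[C@@H]12 | intermediate
46 | (4S,5R,9S,10R)-19-angeloyloxylabda-7,13Z-dien-15-oic acid (CNP0249147.1) | C/C=C(/C)C(=O)OC[C@@]1(C)CCC[C@]2(C)[C@@H](CC/C(C)=C\C(=O)O)C(C)=CC[C@@H]12 | target

Total step count: 26. Longest linear sequence: 26 (the route is fully linear from 1).

**Steps most likely to fail**

Step 12. Four processes may outrun exchange and cyclisation: addition of t-BuLi to the open acrylate, anionic oligomerisation of the acrylate, acyl attack of the C2 carbanion at C19, and oxygen-to-carbon silyl migration from the C9 ether. The fallback sets out from 17 and replaces the carbanion by a radical. Bu3SnH with AIBN in benzene at 80 °C under slow addition turns C2–I into the primary radical. This radical closes ring A by 6-endo addition to C3, because that gives the tertiary α-ester radical, and affords the C4–H decalin ester F1 as C4 epimers. Deprotonation with LiN(i-Pr)2 in THF gives enolate 19, and MeI with DMPU then gives 20, where the route is rejoined.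

Step 14. The pseudo-equatorial 9β-alcohol is a slow substrate for directed oxygen transfer, so it may be oxidised to the enone instead of the olefin being epoxidised. The β face next to C20 may also prove too crowded, and an erosion of the C9 configuration in step 10 would carry through to C7. The fallback sets out from 21 and makes the C7 configuration independent of C9.
- Dess–Martin oxidation gives the 7-en-9-one F2.
- Weitz–Scheffer epoxidation (H2O2, NaOH, MeOH) on the open α face gives the 7α,8α-epoxy ketone F3.
- Wharton transposition (N2H4·H2O, AcOH, MeOH) gives the 8(9)-en-7α-ol F4.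
- Oxidation with MnO2 gives the 8(9)-en-7-one F5.
- Luche reduction with axial hydride delivery from the α face gives the equatorial 7β-ol 25, where the route is rejoined.

Step 17. At 140 °C with acid present the allylic C7 oxygen may be lost by elimination to the 6,8-diene. This can happen before the slow rearrangement takes place, since that rearrangement starts from a pseudo-equatorial C–O bond and forms a bond beside C20. The fallback sets out from 25 and uses a preformed ketene acetal under base-only conditions (Ireland–Claisen).
- Acetylation (Ac2O, pyridine, 4-dimethylaminopyridine) gives the 7β-acetate F6.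
- LiN(i-Pr)2 and TBSCl in THF–DMPU at −78 °C give the silyl ketene acetal F7.
- Warming to reflux in THF brings about the same suprafacial [3,3] shift and gives the C12 silyl ester F8.
- LiAlH4 in refluxing THF reduces both acyl groups to the diol 29, where the route is rejoined.

**Further compounds**
F1 | step 12 | C4–H decalin tert-butyl ester (C4 epimers, otherwise as 20) | CC(C)(C)OC(=O)C1CCC[C@]2(C)[C@@H](O[Si](C)(C)C(C)(C)C)C(C)=CC[C@@H]12
F2 | step 14 | 7-en-9-one | CC(C)(C)OC(=O)[C@@]1(C)CCC[C@]2(C)C(=O)C(C)=CC[C@@H]12
F3 | step 14 | 7α,8α-epoxy-9-ketone | CC(C)(C)OC(=O)[C@@]1(C)CCC[C@]2(C)C(=O)[C@]3(C)O[C@@H]3C[C@@H]12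
F4 | step 14 | 8(9)-en-7α-ol | CC(C)(C)OC(=O)[C@@]1(C)CCC[C@]2(C)C=C(C)[C@H](O)C[C@@H]12
F5 | step 14 | 8(9)-en-7-one | CC(C)(C)OC(=O)[C@@]1(C)CCC[C@]2(C)C=C(C)C(=O)C[C@@H]12
F6 | step 17 | 8(9)-en-7β-yl acetate | CC(C)(C)OC(=O)[C@@]1(C)CCC[C@]2(C)C=C(C)[C@@H](OC(C)=O)C[C@@H]12
F7 | step 17 | 7β-O silyl ketene acetal | CC(C)(C)OC(=O)[C@@]1(C)CCC[C@]2(C)C=C(C)[C@@H](OC(=C)O[Si](C)(C)C(C)(C)C)C[C@@H]12
F8 | step 17 | C12 tert-butyldimethylsilyl ester (9β-CH2CO2TBS, C7=C8) | CC(C)(C)OC(=O)[C@@]1(C)CCC[C@]2(C)[C@@H](CC(=O)O[Si](C)(C)C(C)(C)C)C(C)=CC[C@@H]12
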